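(The readings come from a simulation with made-up constants.)

Eta stands at 107.1 mM of product at 8.1 h, after 108.1 mM at 5.1 h, from 120 mM of partner and 450 mM of substrate. Partner, charged at less than substrate in eta and in theta, is the limiting reagent in both. The quantity to carry is therefore the capture share, the final c(product) divided by the c(partner) charged, which eta gives as a reading of 0.893.

| setting | epsilon | beta | eta | theta |
|---|---|---|---|---|
| substrate | 150 mM | 90.0 mM | 450 mM | 450 mM |
| partner | 120 mM | 60.0 mM | 120 mM | 60.0 mM |
| time |  |  |  | 8.1 h |

| run | time / h | [product] / mM |
|---|---|---|
| epsilon run | 0.32 | 8.6 |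
| epsilon run | 0.51 | 13.8 |
| epsilon run | 0.81 | 20.1 |
| epsilon run | 1.3 | 35.1 |
| epsilon run | 2.0 | 48.3 |
| epsilon run | 3.2 | 63.6 |
| epsilon run | 5.1 | 75.2 |
| epsilon run | 8.1 | 80.1 |
| beta run | 0.32 | 2.9 |
| beta run | 0.51 | 4.0 |
| beta run | 0.81 | 6.6 |
| beta run | 1.3 | 7.6 |
| beta run | 2.0 | 13.3 |
| beta run | 3.2 | 19.1 |
| beta run | 5.1 | 24.0 |
| beta run | 8.1 | 27.2 |
| eta run | 0.32 | 28.7 |
| eta run | 0.51 | 45.8 |
| eta run | 0.81 | 69.7 |
| eta run | 1.3 | 93.9 |
| eta run | 2.0 | 104.9 |
| eta run | 3.2 | 108.3 |
| eta run | 5.1 | 108.1 |
| eta run | 8.1 | 107.1 |

(standard deviation of a reading: 1 mM)

* how the opening rate goes with [partner] round the charge of the epsilon run: the exponent of the rate at two percent of substrate gone to product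
* how the opening rate goes with [substrate] round the charge of the epsilon run: the exponent of the rate at two percent of substrate gone to product (one fixed amount of product, the same in the runs compared)
* product in the theta run at 8.1 h, as a share of the substrate charged

- Overall: substrate + partner -> product.
- Constant volume, constant temperature.
- "The second partner" is partner.
- An order is taken over about fifteen percent of the charge, up and down.

The first 3 readings, summed, estimate the orders. Eta over epsilon gives a substrate exponent of 1.11. Beta over epsilon, taking substrate as first order, gives a partner exponent of 0.918. The reckoning here commits to first order in each.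

Two extreme versions, each solved by hand, frame the estimate for theta. The zero of the scale is a capture share of 1, every partner becoming product, which gives 13.3% of the substrate charged. The low version takes the odds of capture in epsilon, 2.01, and scales them with the substrate charged. That gives a share of 0.858, or 11.4%. This version should run low because epsilon has turned 53.4% of its substrate, more than the 13.3% that the partner charge of theta allows. Eta has the same substrate charge as theta, so its share, assumed here to be independent of the partner charge, places theta at 11.9%.

The forecast, which holds “These plateaus look like a reversible reaction”, gives 0.85, 1.05 and 11.9%.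

The flask gives 11.8% for theta, with exponents of 1.0 for partner and 1.0 for substrate.

    substrate + partner → product + by-product (1.469 M⁻¹ h⁻¹)
    partner → lost reagent (0.1346 h⁻¹)
    substrate + partner + product → 2 product (39.60 M⁻² h⁻¹)

The step from partner to lost reagent moves the readings by 9.7 scatter units, root mean square. Theta's capture share at 8.1 h comes to 0.882, close to eta's reading of 0.893. Beta, charged with 90.0 mM of substrate, holds a share of 0.453 at 8.1 h.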